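## Retrosynthetic overview

1. The last operations are global desilylation and, before it, a catalyst-controlled 1,4-arylation of a chromone, which sets C2. The ring C double bond is therefore saturated last.
2. The C1'' carbinol comes from catalyst-controlled hydrogenation of the 8-acyl ketone. The E-alkene comes from cross metathesis of a C3''-vinyl ketone with an (S)-homoallylic alcohol, whose C7'' centre is set by Keck allylation.
3. The key disconnection is C3''–C4''. The β-carbon of an 8-cinnamoylchromone and vinyl bromide, both electrophiles, are joined through a nickel homoenolate (1-silyloxyallylnickel) bearing a chiral ligand, which sets C3''.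
4. The chalcone comes from 8-acetyl-7-hydroxy-5-methoxychromone and 4-hydroxybenzaldehyde. The chromone comes from symmetric 2',6'-dihydroxy-4'-methoxyacetophenone by iodination and carbonylative alkynylation/cyclisation.
5. Ring order: ring A, ring B and both side-chain arenes are bought. Ring C is the only ring built, as a pyranone in step 2 and as a chromanone in step 10.

Assumption: side-chain carbons are C1''–C9'' counted outward from ring A, and TBS = tert-butyldimethylsilyl; the sense of induction in step 7 is assigned by analogy with benzylic-chloride alkenylations, and the equally available mirror-image ligand is used if a test run shows the opposite sense.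

## Route

Step 1
Reactants: 1 1-(2,6-dihydroxy-4-methoxyphenyl)ethan-1-one
Product: 2 1-(2,6-dihydroxy-3-iodo-4-methoxyphenyl)ethan-1-one
Conditions: NIS (1.0 equiv), CF3CO2H (10 mol %), MeCN, 0 °C
Reagents that add atoms: N-iodosuccinimide, O=C1CCC(=O)N1I
Why: Electrophilic aromatic iodination; the two free ring positions of 1 are equivalent by symmetry, so one equivalent of NIS can give only this mono-iodide.

Step 2
Reactants: 2 1-(2,6-dihydroxy-3-iodo-4-methoxyphenyl)ethan-1-one; 3 ethynyl(trimethyl)silane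
Product: 6 8-acetyl-7-hydroxy-5-methoxy-4H-chromen-4-one, via silylated ynone 4 (not isolated), via enaminone 5 (not isolated)
Conditions: PdCl2(PPh3)2 (3 mol %), CO (5 bar), Et2NH/DMF, 90 °C
Reagents that add atoms: carbon monoxide, [C-]#[O+]; diethylamine, CCNCC (its atoms are present only in 5)
Why: Carbonylative Sonogashira coupling, then amine-induced desilylation/conjugate addition and 6-endo addition–elimination by the only phenol next to the new ynone, which closes ring C with unambiguous regiochemistry.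

Step 3
Reactants: 6 8-acetyl-7-hydroxy-5-methoxy-4H-chromen-4-one; 7 4-hydroxybenzaldehyde
Product: 8 7-hydroxy-8-[(E)-3-(4-hydroxyphenyl)prop-2-enoyl]-5-methoxy-4H-chromen-4-one
Conditions: BF3·OEt2 (0.5 equiv), 1,4-dioxane, 25 °C
Reagents that add atoms: none
Why: Acid-promoted Claisen–Schmidt condensation; the acetyl group is the only enolisable position, the chromone tolerates acid where hydroxide would open it, and dehydration gives the conjugated E-enone.

Step 4
Reactants: 8 7-hydroxy-8-[(E)-3-(4-hydroxyphenyl)prop-2-enoyl]-5-methoxy-4H-chromen-4-one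
Product: 9 7-(TBSO)-8-[(E)-3-(4-TBSO-phenyl)prop-2-enoyl]-5-methoxy-4H-chromen-4-one
Conditions: TBSOTf (2.5 equiv), 2,6-lutidine (3.5 equiv), CH2Cl2, 0 °C
Reagents that add atoms: tert-butyldimethylsilyl triflate, CC(C)(C)[Si](C)(C)OS(=O)(=O)C(F)(F)F
Why: Silyl ether formation; the triflate also silylates the hydrogen-bonded 7-OH, which removes the acidic protons and blocks oxa-Michael closure of the 2'-hydroxychalcone before the reductive coupling.

Step 5
Reactants: 10 tert-butyl(4-iodophenoxy)dimethylsilane; 11 prop-2-en-1-ol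
Product: 12 3-(4-TBSO-phenyl)propanal
Conditions: Pd(OAc)2 (2 mol %), n-Bu4NCl, NaHCO3, DMF, 45 °C
Reagents that add atoms: none
Why: Jeffery-type Heck arylation of allyl alcohol; β-hydride elimination toward the carbinol carbon followed by tautomerisation gives the saturated aldehyde directly.

Step 6
Reactants: 12 3-(4-TBSO-phenyl)propanal; 13 allyl(tributyl)stannane
Product: 14 (3S)-1-(4-TBSO-phenyl)hex-5-en-3-ol
Conditions: (R)-BINOL (10 mol %), Ti(OiPr)4 (10 mol %), 4 Å molecular sieves, CH2Cl2, −20 °C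
Reagents that add atoms: none
Why: Keck asymmetric allylation; the (R)-BINOL–titanium Lewis acid exposes one aldehyde face, which for a linear alkyl aldehyde corresponds to the (S)-carbinol and sets C7''.

Step 7
Reactants: 9 7-(TBSO)-8-[(E)-3-(4-TBSO-phenyl)prop-2-enoyl]-5-methoxy-4H-chromen-4-one; 15 bromoethene
Product: 17 7-(TBSO)-8-[(3R)-3-(4-TBSO-phenyl)pent-4-enoyl]-5-methoxy-4H-chromen-4-one, via triethylsilyl enol ether 16 (not isolated)
Conditions: NiCl2(dme) (10 mol %), (3aS,3a'S,8aR,8a'R)-2,2'-(cyclopropane-1,1-diyl)bis(3a,8a-dihydro-8H-indeno[1,2-d]oxazole) (11 mol %), Mn powder (3 equiv), NaI (0.5 equiv), Et3SiCl (1.5 equiv), 15 (3 equiv, 1 M in THF), DMA, 0 °C; then aq. citric acid, THF, 0 °C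
Reagents that add atoms: chlorotriethylsilane, CC[Si](Cl)(CC)CC (its silyl group is present only in 16)
Why: Proposed new method: Et3SiCl (with iodide) and zerovalent nickel convert the chalcone into a 1-(silyloxy)allylnickel species, a homoenolate equivalent whose normally electrophilic β-carbon C3'' is now metal-bound, and this couples with the second electrophile, vinyl bromide, at the benzylic terminus while Mn turns the catalyst over and the C2-symmetric bis(oxazoline) selects one face of the rapidly equilibrating allyl/benzyl-nickel (or benzylic radical) intermediate to set C3'' as R; the closest known reaction types are the racemic nickel-catalysed reductive conjugate addition of organic halides to enones with chlorosilanes and the nickel/bis(oxazoline)-catalysed enantioconvergent reductive alkenylation of secondary benzylic chlorides, and the much less electrophilic vinylogous-ester C2=C3 bond of the chromone should not compete.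

Step 8
Reactants: 17 7-(TBSO)-8-[(3R)-3-(4-TBSO-phenyl)pent-4-enoyl]-5-methoxy-4H-chromen-4-one; 14 (3S)-1-(4-TBSO-phenyl)hex-5-en-3-ol
Product: 18 7-(TBSO)-8-[(3R,4E,7S)-3,9-bis(4-TBSO-phenyl)-7-hydroxynon-4-enoyl]-5-methoxy-4H-chromen-4-one
Conditions: second-generation Hoveyda–Grubbs catalyst (5 mol %), 1,4-benzoquinone (10 mol %), 14 (2 equiv), CH2Cl2, 40 °C
Reagents that add atoms: none
Why: Olefin cross metathesis; the unhindered homoallylic alcohol (in excess) cross-couples with the allylically branched, slowly homodimerising vinyl group of 17, the branching at C3'' enforces the E-alkene, benzoquinone suppresses ruthenium-hydride isomerisation, and no stereocentre is touched.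

Step 9
Reactants: 18 7-(TBSO)-8-[(3R,4E,7S)-3,9-bis(4-TBSO-phenyl)-7-hydroxynon-4-enoyl]-5-methoxy-4H-chromen-4-one
Product: 19 7-(TBSO)-8-[(1S,3R,4E,7S)-3,9-bis(4-TBSO-phenyl)-1,7-dihydroxynon-4-en-1-yl]-5-methoxy-4H-chromen-4-one
Conditions: H2 (20 bar), RuH(BH4)[(R)-xylbinap][(R,R)-dpen] (1 mol %), i-PrOH/THF, 30 °C
Reagents that add atoms: none
Why: Noyori-type bifunctional asymmetric ketone hydrogenation; the (R)-diphosphine/(R,R)-diamine ruthenium hydride reduces the aryl alkyl ketone in an outer-sphere step on the face that gives the (S)-carbinol at C1'', while the isolated C=C bond and the vinylogous-ester carbonyl of the chromone are left alone and the base-free precatalyst spares the aryl silyl ethers.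

Step 10
Reactants: 19 7-(TBSO)-8-[(1S,3R,4E,7S)-3,9-bis(4-TBSO-phenyl)-1,7-dihydroxynon-4-en-1-yl]-5-methoxy-4H-chromen-4-one; 20 (4-TBSO-phenyl)boronic acid
Product: 21 (2S)-7-(TBSO)-8-[(1S,3R,4E,7S)-3,9-bis(4-TBSO-phenyl)-1,7-dihydroxynon-4-en-1-yl]-2-(4-TBSO-phenyl)-5-methoxy-2,3-dihydro-4H-chromen-4-one
Conditions: [Rh(OH)(cod)]2 (2.5 mol %), (S)-MeO-F12-BIPHEP (5.5 mol %), 20 (2 equiv), toluene/H2O, 25 °C
Reagents that add atoms: none
Why: Hayashi–Miyaura asymmetric 1,4-addition; the aryl-rhodium species from 20 inserts the chromone C2=C3 bond on the face left open by the (S)-biaryl diphosphine, giving the (2S)-flavanone under catalyst control, and the neutral medium avoids retro-oxa-Michael racemisation.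

Step 11
Reactants: 21 (2S)-7-(TBSO)-8-[(1S,3R,4E,7S)-3,9-bis(4-TBSO-phenyl)-1,7-dihydroxynon-4-en-1-yl]-2-(4-TBSO-phenyl)-5-methoxy-2,3-dihydro-4H-chromen-4-one
Product: 22 (2S)-8-[(1S,3R,4E,7S)-1,7-dihydroxy-3,9-bis(4-hydroxyphenyl)non-4-en-1-yl]-7-hydroxy-2-(4-hydroxyphenyl)-5-methoxy-2,3-dihydro-4H-chromen-4-one
Conditions: n-Bu4NF (4.4 equiv), AcOH (4.4 equiv), THF, 0 °C
Reagents that add atoms: none
Why: Fluoride-mediated desilylation; only labile aryl silyl ethers have to be cleaved, and the acetic acid buffer keeps the medium near neutral, so neither the flavanone C2 centre (base) nor the electron-rich benzylic carbinol C1'' (acid) is scrambled.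

## Compound list

1 | 1-(2,6-dihydroxy-4-methoxyphenyl)ethan-1-one | CC(=O)c1c(O)cc(OC)cc1O | starting material
2 | 1-(2,6-dihydroxy-3-iodo-4-methoxyphenyl)ethan-1-one | CC(=O)c1c(O)c(I)c(OC)cc1O | intermediate
3 | ethynyl(trimethyl)silane | C#C[Si](C)(C)C | starting material
4 | 1-(3-acetyl-2,4-dihydroxy-6-methoxyphenyl)-3-(trimethylsilyl)prop-2-yn-1-one | CC(=O)c1c(O)c(C(=O)C#C[Si](C)(C)C)c(OC)cc1O | intermediate (not isolated)
5 | (E)-1-(3-acetyl-2,4-dihydroxy-6-methoxyphenyl)-3-(diethylamino)prop-2-en-1-one | CC(=O)c1c(O)c(C(=O)/C=C/N(CC)CC)c(OC)cc1O | intermediate (not isolated)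
6 | 8-acetyl-7-hydroxy-5-methoxy-4H-chromen-4-one | COc1cc(O)c(C(C)=O)c2c1C(=O)C=CO2 | intermediate
7 | 4-hydroxybenzaldehyde | O=Cc1ccc(O)cc1 | starting material
8 | 7-hydroxy-8-[(E)-3-(4-hydroxyphenyl)prop-2-enoyl]-5-methoxy-4H-chromen-4-one | COc1cc(O)c(C(=O)/C=C/c2ccc(O)cc2)c2c1C(=O)C=CO2 | intermediate
9 | 7-(TBSO)-8-[(E)-3-(4-TBSO-phenyl)prop-2-enoyl]-5-methoxy-4H-chromen-4-one | COc1cc(O[Si](C)(C)C(C)(C)C)c(C(=O)/C=C/c2ccc(O[Si](C)(C)C(C)(C)C)cc2)c2c1C(=O)C=CO2 | intermediate
10 | tert-butyl(4-iodophenoxy)dimethylsilane | CC(C)(C)[Si](C)(C)Oc1ccc(I)cc1 | starting material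
11 | prop-2-en-1-ol | C=CCO | starting material
12 | 3-(4-TBSO-phenyl)propanal | O=CCCc1ccc(O[Si](C)(C)C(C)(C)C)cc1 | intermediate
13 | allyl(tributyl)stannane | C=CC[Sn](CCCC)(CCCC)CCCC | starting material
14 | (3S)-1-(4-TBSO-phenyl)hex-5-en-3-ol | C=CC[C@@H](O)CCc1ccc(O[Si](C)(C)C(C)(C)C)cc1 | intermediate
15 | bromoethene | C=CBr | starting material
16 | 7-(TBSO)-8-[(1Z,3S)-3-(4-TBSO-phenyl)-1-(triethylsilyloxy)penta-1,4-dien-1-yl]-5-methoxy-4H-chromen-4-one | COc1cc(O[Si](C)(C)C(C)(C)C)c(/C(O[Si](CC)(CC)CC)=C/[C@H](C=C)c2ccc(O[Si](C)(C)C(C)(C)C)cc2)c2c1C(=O)C=CO2 | intermediate (not isolated)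
17 | 7-(TBSO)-8-[(3R)-3-(4-TBSO-phenyl)pent-4-enoyl]-5-methoxy-4H-chromen-4-one | COc1cc(O[Si](C)(C)C(C)(C)C)c(C(=O)C[C@H](C=C)c2ccc(O[Si](C)(C)C(C)(C)C)cc2)c2c1C(=O)C=CO2 | intermediate
18 | 7-(TBSO)-8-[(3R,4E,7S)-3,9-bis(4-TBSO-phenyl)-7-hydroxynon-4-enoyl]-5-methoxy-4H-chromen-4-one | COc1cc(O[Si](C)(C)C(C)(C)C)c(C(=O)C[C@H](/C=C/C[C@@H](O)CCc2ccc(O[Si](C)(C)C(C)(C)C)cc2)c2ccc(O[Si](C)(C)C(C)(C)C)cc2)c2c1C(=O)C=CO2 | intermediate
19 | 7-(TBSO)-8-[(1S,3R,4E,7S)-3,9-bis(4-TBSO-phenyl)-1,7-dihydroxynon-4-en-1-yl]-5-methoxy-4H-chromen-4-one | COc1cc(O[Si](C)(C)C(C)(C)C)c([C@@H](O)C[C@H](/C=C/C[C@@H](O)CCc2ccc(O[Si](C)(C)C(C)(C)C)cc2)c2ccc(O[Si](C)(C)C(C)(C)C)cc2)c2c1C(=O)C=CO2 | intermediate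
20 | (4-TBSO-phenyl)boronic acid | CC(C)(C)[Si](C)(C)Oc1ccc(B(O)O)cc1 | starting material
21 | (2S)-7-(TBSO)-8-[(1S,3R,4E,7S)-3,9-bis(4-TBSO-phenyl)-1,7-dihydroxynon-4-en-1-yl]-2-(4-TBSO-phenyl)-5-methoxy-2,3-dihydro-4H-chromen-4-one | COc1cc(O[Si](C)(C)C(C)(C)C)c([C@@H](O)C[C@H](/C=C/C[C@@H](O)CCc2ccc(O[Si](C)(C)C(C)(C)C)cc2)c2ccc(O[Si](C)(C)C(C)(C)C)cc2)c2c1C(=O)C[C@@H](c1ccc(O[Si](C)(C)C(C)(C)C)cc1)O2 | intermediate
22 | (2S)-8-[(1S,3R,4E,7S)-1,7-dihydroxy-3,9-bis(4-hydroxyphenyl)non-4-en-1-yl]-7-hydroxy-2-(4-hydroxyphenyl)-5-methoxy-2,3-dihydro-4H-chromen-4-one | COc1cc(O)c([C@@H](O)C[C@H](/C=C/C[C@@H](O)CCc2ccc(O)cc2)c2ccc(O)cc2)c2c1C(=O)C[C@@H](c1ccc(O)cc1)O2 | target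

## Step count and riskiest steps

Total step count: 11. Longest linear sequence: 9 (steps 1–4 and 7–11).

(a) The coupling in step 7 is the least certain operation.
- Risks: it is a new enantioselective variant. Chalcone 9 may simply be reduced or hydrodimerised, the ee may be low, and the chromone could compete.
- Fallback: this sets out from 9 and comes back at 17. It keeps the β-carbon nucleophilic but stores it as an isolable boron homoenolate instead of a transient nickel species.
- First, copper-catalysed enantioselective conjugate borylation (CuCl, NaOt-Bu, a Josiphos-type ligand, B2pin2, MeOH, THF) gives 7-(TBSO)-8-[(3S)-3-(4-TBSO-phenyl)-3-(4,4,5,5-tetramethyl-1,3,2-dioxaborolan-2-yl)propanoyl]-5-methoxy-4H-chromen-4-one F1.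
- Its secondary benzylic C–B bond is then coupled with bromoethene 15 with retention (Pd2(dba)3, PPh3, Ag2O, DME, 70 °C) to give 17.

(b) The hydrogenation in step 9 is the second risk.
- Risks: the ketone carries two ortho substituents, and it must be reduced ahead of the chromone carbonyl with high facial control.
- Fallback: this sets out from 18 and comes back at 22. It postpones the reduction and makes it intramolecular.
- Arylation of 18 with 20 under the conditions of step 10 gives (2S)-7-(TBSO)-8-[(3R,4E,7S)-3,9-bis(4-TBSO-phenyl)-7-hydroxynon-4-enoyl]-2-(4-TBSO-phenyl)-5-methoxy-2,3-dihydro-4H-chromen-4-one F2.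
- Buffered n-Bu4NF/AcOH then frees (2S)-7-hydroxy-8-[(3R,4E,7S)-7-hydroxy-3,9-bis(4-hydroxyphenyl)non-4-enoyl]-2-(4-hydroxyphenyl)-5-methoxy-2,3-dihydro-4H-chromen-4-one F3.
- Excess Ipc2BCl binds to 7-OH as a borinate and delivers its hydride only to the neighbouring C1'' ketone. The C4 ketone has only the 5-OMe group beside it and is not reached.
- The reagent antipode is fixed by a trial on the simple 2-acylphenol 6.

(c) The carbonylative annulation in step 2 is the third risk.
- Risks: the iodide is hindered and electron-rich. Direct, non-carbonylative alkynylation followed by benzofuran formation, or 5-exo closure, can compete.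
- Fallback: this sets out from 1 and comes back at 6. It closes ring C by Friedel–Crafts acylation instead of palladium carbonylation.
- DABCO-catalysed oxa-Michael addition of one of the two equivalent phenols of 1 to tert-butyl propiolate gives tert-butyl (E)-3-(2-acetyl-3-hydroxy-5-methoxyphenoxy)prop-2-enoate F4.
- Eaton's reagent (P2O5 in MeSO3H, 40 °C) cleaves the ester and acylates the only C–H ortho to the aryloxy oxygen, giving 6 without passing through 2–5.

## Further compounds

F1 | step 7 | 7-(TBSO)-8-[(3S)-3-(4-TBSO-phenyl)-3-(4,4,5,5-tetramethyl-1,3,2-dioxaborolan-2-yl)propanoyl]-5-methoxy-4H-chromen-4-one | COc1cc(O[Si](C)(C)C(C)(C)C)c(C(=O)C[C@H](B2OC(C)(C)C(C)(C)O2)c2ccc(O[Si](C)(C)C(C)(C)C)cc2)c2c1C(=O)C=CO2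
F2 | step 9 | (2S)-7-(TBSO)-8-[(3R,4E,7S)-3,9-bis(4-TBSO-phenyl)-7-hydroxynon-4-enoyl]-2-(4-TBSO-phenyl)-5-methoxy-2,3-dihydro-4H-chromen-4-one | COc1cc(O[Si](C)(C)C(C)(C)C)c(C(=O)C[C@H](/C=C/C[C@@H](O)CCc2ccc(O[Si](C)(C)C(C)(C)C)cc2)c2ccc(O[Si](C)(C)C(C)(C)C)cc2)c2c1C(=O)C[C@@H](c1ccc(O[Si](C)(C)C(C)(C)C)cc1)O2
F3 | step 9 | (2S)-7-hydroxy-8-[(3R,4E,7S)-7-hydroxy-3,9-bis(4-hydroxyphenyl)non-4-enoyl]-2-(4-hydroxyphenyl)-5-methoxy-2,3-dihydro-4H-chromen-4-one | COc1cc(O)c(C(=O)C[C@H](/C=C/C[C@@H](O)CCc2ccc(O)cc2)c2ccc(O)cc2)c2c1C(=O)C[C@@H](c1ccc(O)cc1)O2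
F4 | step 2 | tert-butyl (E)-3-(2-acetyl-3-hydroxy-5-methoxyphenoxy)prop-2-enoate | CC(=O)c1c(O)cc(OC)cc1O/C=C/C(=O)OC(C)(C)C
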